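(The numbers in the tables were generated by integration with constants of no real substance.)

Exchanges are conserved: once incoming ligand has reacted, it stands on a complex, once on complex with one exchanged, twice on complex with two exchanged, and once in each side product.

| setting | cedar | alder | ash | elm | grey | amber | violet | teal |
|---|---|---|---|---|---|---|---|---|
| starting complex | 0.28 M | 0.19 M | 0.42 M | 0.28 M | 0.28 M (in portions, 3, over 80 s) | 0.28 M | 0.28 M | 0.28 M (fed, over 80 s) |
| incoming ligand | 0.50 equiv | 0.50 equiv | 0.50 equiv | 0.50 equiv | 0.500 equiv | 0.500 equiv (fed, over 80 s) | 0.500 equiv | 0.500 equiv |
| leaving ligand | 1 equiv | 1 equiv | 1 equiv | 2 equiv | 1.00 equiv | 1.00 equiv | 1.00 equiv | 1.00 equiv |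
| remark | run made earlier | run made earlier | run made earlier | run made earlier | first portion at the start, last at 80 s | all else is in the flask from the start; the feed brings no volume worth counting | everything together at the start | all else is in the flask from the start; the feed brings no volume worth counting |
| time |  |  |  |  | 3.0 min | 3.0 min | 3.0 min | 3.0 min |

- cedar (time / s: complex with one exchanged / %, complex with two exchanged / %): 15.0: 23.6, 12.7; 40.0: 22.7, 9.7; 80.0: 16.9, 9.6; 120: 14.0, 8.9
- alder (time / min: complex with one exchanged / %, complex with two exchanged / %): 0.417: 25.4, 11.6; 1.33: 20.7, 10.4; 2.50: 15.3, 11.0; 4.00: 12.1, 9.2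
- ash (time / min: complex with one exchanged / %, complex with two exchanged / %): 0.417: 23.5, 10.2; 1.33: 15.3, 11.5; 2.50: 10.1, 9.7; 4.00: 5.5, 9.0
- elm (time / min: complex with one exchanged / %, complex with two exchanged / %): 0.417: 23.9, 11.4; 1.33: 18.4, 11.8; 2.50: 13.5, 8.3; 4.00: 9.7, 11.2

(each reading ± 1 percentage point)

- percentages count the starting complex that a species holds: one side product counts as two
- steps under discussion: starting complex + incoming ligand <-> leaving ligand + complex with one exchanged; complex with one exchanged + incoming ligand <-> leaving ligand + complex with two exchanged; complex with two exchanged + incoming ligand <-> leaving ligand + complex with three exchanged; complex with three exchanged + incoming ligand <-> leaving ligand + complex with four exchanged; leaving ligand -> by-product carried off; incoming ligand -> decomposition product; starting complex + complex with one exchanged -> side product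

- the best flask by share of complex with one exchanged in complex with one exchanged plus complex with two exchanged; "all alike" if 1.5 percentage points covers them all (grey / amber / violet / teal / all alike)
- share of complex with one exchanged in complex with one exchanged plus complex with two exchanged at the end, grey
- share of complex with one exchanged in complex with one exchanged plus complex with two exchanged at the end, amber
- share of complex with one exchanged in complex with one exchanged plus complex with two exchanged at the end, violet
- share of complex with one exchanged in complex with one exchanged plus complex with two exchanged at the end, teal

In cedar at 15.0 s, [complex with one exchanged] + 2[complex with two exchanged] stood at 49.0% of the starting complex against a charge of 0.50 equiv, so I took the incoming ligand, the limiting reagent, as spent. After that I froze [complex with two exchanged] at 9.40%, while [complex with one exchanged] fell, and at 4.00 min it was lower in ash, 5.5%, than in alder, 12.1%.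

Each exchange lost from view took one starting complex into side product, so at this charge, ignoring higher exchanges, [starting complex] = [complex with one exchanged] + 3[complex with two exchanged]. In cedar that gave 61.7% falling to 40.7%, a mean of 0.143 M. The fall of complex with one exchanged then gave 0.0347 L mol⁻¹ s⁻¹, my loss constant, its first-order rate of loss per unit [starting complex]. Carried to 3.0 min, this left violet, cedar's recipe, with 11.0% of complex with one exchanged, a share of 54.0%.

The forecast chose amber, at 56%, with violet at 52%, below my share, and grey at 28% and teal at 25%, since “early complex sees excess ligand and over-exchanges”.

The simulation gave amber at 57.9%, violet 54.9%, grey 40.5% and teal 42.9%, so grey and teal stood 12 percentage points and 18 points above the forecast.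

    starting complex + incoming ligand ⇌ leaving ligand + complex with one exchanged (K = 34.0, k = 0.890 L mol⁻¹ s⁻¹)
    complex with one exchanged + incoming ligand ⇌ leaving ligand + complex with two exchanged (K = 31.0, k = 1.30 L mol⁻¹ s⁻¹)
    complex with two exchanged + incoming ligand ⇌ leaving ligand + complex with three exchanged (K = 2.00, k = 0.0300 L mol⁻¹ s⁻¹)
    complex with three exchanged + incoming ligand ⇌ leaving ligand + complex with four exchanged (K = 1.30, k = 0.780 L mol⁻¹ s⁻¹)
    leaving ligand → by-product carried off (k = 0.0190 s⁻¹)
    incoming ligand → decomposition product (k = 5.50 × 10⁻⁵ s⁻¹)
    starting complex + complex with one exchanged → side product (k = 0.0410 L mol⁻¹ s⁻¹)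

In grey at 3.00 min, complex with one exchanged was made at 0.239 of the rate at which it was used up, each step taken net, and with 54.8% of the starting complex standing, the loss constant gave it a lifetime of 188 s. In the neighbour flask, grey with 1.1 M of starting complex charged, 34.1% stood at that time, the same constant gave a shorter lifetime of 76.8 s, and complex with one exchanged ended at 5.31%, lower than grey's 9.59%.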